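**Retrosynthetic overview**

1. The acetate C–O bond and the aryl–C(carbinol) bond are cut last: this gives 3,4-dimethoxyphenylmagnesium bromide and an α-methyl aldehyde carried by the cyclohexadienone (Felkin–Anh addition, acetyl trap in the same flask).
2. Enabling feature: after that cut, the aldehyde carbon, the methyl-bearing carbon, the quaternary methoxy ring carbon C-4 and the ring alkene C-3=C-2 (C-2 carries the allyl group) form a pent-4-enal. A retro-Claisen shift therefore moves the side chain onto an (E)-prop-1-enyloxy group on the allyl-bearing carbon, giving a 6-allyl-6-alkoxycyclohexa-2,4-dienone whose C–O bond and stereocentre are absent from the target and are consumed when the quaternary centre is made.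
3. The propenyl ether comes from the O-allyl ether (Ir-catalysed alkene isomerisation, same flask), this from the tertiary o-quinol, and this from enantioselective mono-allylation of C2v-symmetric 4,5-dimethoxy-1,2-benzoquinone, made from catechol.
4. Rings: the six-membered carbocycle is that of catechol, dearomatised in the first step and never re-closed; the dimethoxybenzene ring is bought as the Grignard reagent; no ring is formed in the route.

Key step: step 4

The ligand enantiomer of the scandium–pybox catalyst in step 2 is chosen to deliver the (S)-carbinol.

**Step 1**
Reactants: 1 catechol (benzene-1,2-diol)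
Product: 2 4,5-dimethoxycyclohexa-3,5-diene-1,2-dione (4,5-dimethoxy-1,2-benzoquinone)
Conditions: NaIO3, MeOH, 0 °C → rt
Reagents that add atoms: methanol (CO)
Why: Oxidative methoxylation of catechol: iodate oxidises it to o-benzoquinone, which takes up methanol twice by conjugate addition with re-oxidation after each addition and stops at the push–pull stabilised dimethoxy-o-quinone.

**Step 2**
Reactants: 2 4,5-dimethoxycyclohexa-3,5-diene-1,2-dione
Product: 3 (6S)-6-hydroxy-3,4-dimethoxy-6-(prop-2-en-1-yl)cyclohexa-2,4-dien-1-one
Conditions: allylSnBu3, Sc(OTf)3 (10 mol%), inda-pybox (12 mol%, antipode that gives (6S)-3), 4 Å MS, CH2Cl2, −78 → −40 °C; aq. NaHCO3 at −78 °C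
Reagents that add atoms: allyltributylstannane (C=CC[Sn](CCCC)(CCCC)CCCC)
Why: Chiral Lewis acid-catalysed carbonyl allylation of a chelating cyclic 1,2-dicarbonyl compound (closest case: Sc(III)–pybox allylation of isatins): the dione binds scandium through both oxygens, the two carbonyl groups are homotopic, so 1,2-addition to either one from the open face of the chelate should give the same (6S)-carbinol, and the low temperature keeps the C-allyl group from migrating.

**Step 3**
Reactants: 3 (6S)-6-hydroxy-3,4-dimethoxy-6-(prop-2-en-1-yl)cyclohexa-2,4-dien-1-one
Product: 4 (6S)-3,4-dimethoxy-6-(prop-2-en-1-yl)-6-(prop-2-en-1-yloxy)cyclohexa-2,4-dien-1-one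
Conditions: allyl iodide, Ag2O, 4 Å MS, Et2O, rt, dark
Reagents that add atoms: allyl iodide (C=CCI)
Why: Silver(I) oxide-promoted Williamson-type O-alkylation allylates the tertiary α-ketol without a free alkoxide, so neither an anionic oxy-Cope shift of the C-allyl group nor an α-ketol shift (which would racemise C-6) should start; the stereocentre is not touched.

**Step 4**
Reactants: 4 (6S)-3,4-dimethoxy-6-(prop-2-en-1-yl)-6-(prop-2-en-1-yloxy)cyclohexa-2,4-dien-1-one; 5 3,4-dimethoxyphenylmagnesium bromide
Product: 9 (1R,2R)-1-(3,4-dimethoxyphenyl)-2-[(1R)-1,2-dimethoxy-4-oxo-5-(prop-2-en-1-yl)cyclohexa-2,5-dien-1-yl]propyl acetate, via (E)-propenyl ether 6 (not isolated), via aldehyde 7 (not isolated), via magnesium alkoxide 8 (not isolated)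
Conditions: [Ir(cod)(PMePh2)2]PF6 (2 mol%, activated with H2, then degassed), THF, rt; PPh3 (10 mol%), 60 °C; 5, THF, −78 °C; Ac2O, DMAP (5 mol%), −78 → 0 °C; aq. NaHCO3
Reagents that add atoms: acetic anhydride (CC(=O)OC(C)=O)
Why: The cationic iridium hydride moves the double bond of the O-allyl group, the only oxygen-activated and the less hindered of the two terminal alkenes, into conjugation with oxygen and should give the (E)-prop-1-enyl ether 6, an allyl vinyl ether whose allyl part is C6–C5=C4 of the dienone; on warming, 6 should undergo the Claisen [3,3] shift, which breaks the temporary C6–O bond, joins the enol ether carbon to the methoxy-bearing C4 and turns the linear 2,4-dienone into the cross-conjugated 2,5-dienone aldehyde 7, to which Grignard reagent 5 adds at −78 °C before alkoxide 8 is acetylated in the same flask. The closest known reaction types are the iridium-catalysed isomerisation–Claisen rearrangement of di(allyl) ethers with derivatisation of the aldehyde in situ, the Cope step of the para-Claisen rearrangement (6-allylcyclohexa-2,4-dienone to 4-allylcyclohexa-2,5-dienone), which shows that [3,3] shifts across this ring are easy, and the Felkin–Anh addition of a Grignard reagent with acylative quench. No ring is closed: the only cyclic array is the six-membered chair transition state of the sigmatropic shift, suprafacial on the ring. The quaternary centre is set by chirality transfer from the sacrificial C6 centre (the new C–C bond forms on the ring face that carried the oxygen, so (6S) gives (1R) in 7), the methyl-bearing centre by the chair transition state in which the methyl group of the (E)-enol ether is pseudo-equatorial (giving (2S) in 7), and the carbinol centre by Felkin–Anh attack of the aryl group anti to the quaternary carbon, which places the oxygen syn to the methyl group. The step needs chemoselective isomerisation (secured by the ether oxygen and the neopentyl position of the C-allyl group, with PPh3 stopping the catalyst before heating), Claisen shift ahead of the Cope shift of the C-allyl group (the C–O bond is the weaker σ-bond and a C=O bond is gained), and 1,2-addition to the aldehyde alone (the ring carbonyl is a hindered vinylogous ester). Non-chelating THF at −78 °C and immediate acylation are chosen so that the β-methoxy group does not reverse the facial preference and the alkoxide does not add to the methoxy-enone.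

**Compound list**

1 | catechol (benzene-1,2-diol) | Oc1ccccc1O | starting material
2 | 4,5-dimethoxycyclohexa-3,5-diene-1,2-dione | COC1=CC(=O)C(=O)C=C1OC | intermediate
3 | (6S)-6-hydroxy-3,4-dimethoxy-6-(prop-2-en-1-yl)cyclohexa-2,4-dien-1-one | O=C1C=C(OC)C(OC)=C[C@@]1(O)CC=C | intermediate
4 | (6S)-3,4-dimethoxy-6-(prop-2-en-1-yl)-6-(prop-2-en-1-yloxy)cyclohexa-2,4-dien-1-one | O=C1C=C(OC)C(OC)=C[C@@]1(OCC=C)CC=C | intermediate
5 | 3,4-dimethoxyphenylmagnesium bromide (commercial THF solution) | COc1ccc([Mg]Br)cc1OC | starting material
6 | (6S)-3,4-dimethoxy-6-(prop-2-en-1-yl)-6-[(1E)-prop-1-en-1-yloxy]cyclohexa-2,4-dien-1-one | O=C1C=C(OC)C(OC)=C[C@@]1(O/C=C/C)CC=C | intermediate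
7 | (2S)-2-[(1R)-1,2-dimethoxy-4-oxo-5-(prop-2-en-1-yl)cyclohexa-2,5-dien-1-yl]propanal | C=CCC1=C[C@@](OC)([C@H](C)C=O)C(OC)=CC1=O | intermediate
8 | bromomagnesium (1R,2R)-1-(3,4-dimethoxyphenyl)-2-[(1R)-1,2-dimethoxy-4-oxo-5-(prop-2-en-1-yl)cyclohexa-2,5-dien-1-yl]propan-1-olate | C=CCC1=C[C@@](OC)([C@H](C)[C@@H](O[Mg]Br)c2ccc(OC)c(OC)c2)C(OC)=CC1=O | intermediate
9 | (1R,2R)-1-(3,4-dimethoxyphenyl)-2-[(1R)-1,2-dimethoxy-4-oxo-5-(prop-2-en-1-yl)cyclohexa-2,5-dien-1-yl]propyl acetate | C=CCC1=C[C@@](OC)([C@H](C)[C@@H](OC(C)=O)c2ccc(OC)c(OC)c2)C(OC)=CC1=O | target

**Step count and risks**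

Total step count: 4. Longest linear sequence: 4 steps (catechol to the target).

Steps most likely to fail:

Step 4. What may go wrong: after the sigmatropic stage, the Grignard reagent may deprotonate the aldehyde at its α-carbon (followed by loss of methoxide from the ring and re-aromatisation), the magnesium alkoxide may attack the methoxy-substituted enone carbon with ring closure, or β-methoxy chelation may erode the Felkin preference. Fallback: the one-pot sequence is stopped after the heating stage and aldehyde 7 is isolated by filtration through neutral alumina. The aryl group is then transferred under catalyst control from a weakly basic arylzinc reagent (3,4-dimethoxyphenylboronic acid, Et2Zn, chiral amino-alcohol ligand such as (−)-3-exo-morpholinoisoborneol, toluene, −10 °C), the ligand enantiomer being chosen to reinforce the Felkin preference. After aqueous work-up this should give the carbinol (4R)-4-[(1R,2R)-1-(3,4-dimethoxyphenyl)-1-hydroxypropan-2-yl]-4,5-dimethoxy-2-(prop-2-en-1-yl)cyclohexa-2,5-dien-1-one F1. Acetylation without a metal alkoxide (Ac2O, pyridine, DMAP, 0 °C) then leads to the target. The fallback sets out from 7 and comes back at 9.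

Step 2. What may go wrong: insufficient enantiofacial discrimination through uncatalysed or non-chelated background allylation, or Lewis acid-induced migration of the new C-allyl group. Fallback: asymmetric catalysis is replaced by resolution. Compound 2 is allylated without chiral control (allyltributylstannane, BF3·OEt2, CH2Cl2, −78 °C) to the racemic o-quinol rac-6-hydroxy-3,4-dimethoxy-6-(prop-2-en-1-yl)cyclohexa-2,4-dien-1-one F2. This is O-allylated as in step 3 to the racemic ether rac-3,4-dimethoxy-6-(prop-2-en-1-yl)-6-(prop-2-en-1-yloxy)cyclohexa-2,4-dien-1-one F3. The enantiomers of this ether are separated by preparative chromatography on a chiral stationary phase, and the (6S)-enantiomer is 4. The fallback sets out from 2 and comes back at 4.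

Step 3. What may go wrong: slow etherification of the hindered tertiary hydroxyl group, so that α-ketol shift (racemisation of C-6) or Cope shift of the C-allyl group competes; in addition, the later iridium-catalysed isomerisation may be inhibited by binding of the diene to the metal or may fail to distinguish the two allyl groups. Fallback: O-alkenylation replaces O-allylation and isomerisation. Copper(II)-promoted oxidative coupling (Chan–Lam type) of 3 with (E)-prop-1-enylboronic acid pinacol ester (Cu(OAc)2, Et3N, 4 Å MS, CH2Cl2, rt, air) proceeds with retention of alkene geometry and should give propenyl ether 6 directly. Compound 6 is purified cold and enters step 4 at the heating stage, without iridium. The fallback sets out from 3 and comes back at 6; it makes no new compound.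

**Further compounds**

F1 | step 4 | (4R)-4-[(1R,2R)-1-(3,4-dimethoxyphenyl)-1-hydroxypropan-2-yl]-4,5-dimethoxy-2-(prop-2-en-1-yl)cyclohexa-2,5-dien-1-one | C=CCC1=C[C@@](OC)([C@H](C)[C@@H](O)c2ccc(OC)c(OC)c2)C(OC)=CC1=O
F2 | step 2 | rac-6-hydroxy-3,4-dimethoxy-6-(prop-2-en-1-yl)cyclohexa-2,4-dien-1-one | O=C1C=C(OC)C(OC)=CC1(O)CC=C
F3 | step 2 | rac-3,4-dimethoxy-6-(prop-2-en-1-yl)-6-(prop-2-en-1-yloxy)cyclohexa-2,4-dien-1-one | O=C1C=C(OC)C(OC)=CC1(OCC=C)CC=C
F0 | step 3 | none | none
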